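The pitfall with a column of percentages is to read it as a property of the reaction and carry it unchanged to a flask with another charge of D.

common to all: J 200 mM (held)
- larch: D 0.57 M; run made earlier
- beta: D 1.0 M; time 2.0 h
- delta: D 0.40 M; time 2.0 h
- eta: D 0.80 M; time 2.0 h
- zeta: D 2.5 M; time 2.0 h
- gamma: D 3.0 M; time 2.0 h
- theta: D 1.5 M; time 2.0 h

- ranking by amount of X, in percent of the D charged, from high to low, at 2.0 h (beta / delta / eta / zeta / gamma / theta)
- the amount of X, in percent of the D charged of the flask you put first, at 2.0 h
- the amount of X, in percent of the D charged of the flask you put last, at 2.0 h

- the numbers in the tables scatter by 0.5 percentage points (one standard deviation)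
- at the start none of J is in solution

larch run (percent of the D charged): time / min: X / % = 8.00: 2.5; 20.0: 11.8; 40.0: 26.3; 60.0: 39.7; 80.0: 51.6

(each reading ± 0.5 percentage points)

We read the larch table by one quantity, the mean pace: the share of the remaining D that goes per minute over a stretch, which is the log of the fraction remaining at its start over that at its end, divided by its length (an apparent pseudo-first-order constant). The first row gives 0.00316 /min. Between the second and third rows the pace is 0.00898 /min, faster than at first, and between the last two it is 0.0110 /min, faster again. D falls as time passes, so this one run cannot say which of the two lifts the pace.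

We replace that climb by its mean from 20.0 min to 80.0 min, which is 0.0100 /min. As a check, this mean gives 27.8% at 40.0 min against the reading of 26.3%, an error of 1.5 percentage points. That is tolerable for a bracket.

Carried on to 2.0 h, this pace puts larch at 67.6% of X, and that is our upper mark for a flask that keeps the pace whatever its charge. For the opposite picture, suppose gamma turns over the same amount per minute as larch did; it then reaches 15.1%. So we expect X to fall as the charge rises, with gamma between 15.1% and 67.6%. Delta, whose charge is smaller than larch's, we put first by that same expectation, without a figure of its own.

The forecast gives single numbers where we give a bracket: delta > eta > beta > theta > zeta > gamma, with 77% first and 25% last, from the reading that “the rate saturates in D”.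

The flasks give delta > eta > beta > theta > zeta > gamma, with delta first at 74.5% and gamma last at 35.9%, and this figure for gamma lies inside our bracket.

Behind this stand the following steps, with Q the dissolved J, L a form Q passes into, and Z a by-product:

    D + Q ⇌ X + Z (K = 68.9, k = 0.111 /M/min)
    J ⇌ Q, rate k2*(csat - [Q]) (kL = 0.0615 /min)
    Q ⇌ L (K = 2.50, k = 0.0406 /min)

Gamma is not at rest at 2.0 h, with 64% of its D still there. Its own mean pace from 1.00 h to 2.0 h is 0.00410 /min, a fraction 0.410 of the larch pace. Carried one hour on, it gives 49.9%, and the same flask read at 3.0 h stands at 51.5%. Carried to 20.0 h, it gives 99.2%, but gamma left that long stands at 84.5%, a gain of 49 points, and delta gains 23 points to stand at 97.3%.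

The runs are simulated with made-up constants; scatter was added.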